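Ring A is disconnected across C1'–C2' and C5'–C6': a 1,2,3-trisubstituted resorcinol ring in which chain carbon C1 sits on C1' between the oxygens on C2' and C6' is exactly what a vinylketene (supplying C2'–C5') and a 1-methoxyalkyne (supplying C6' and C1') deliver. One thermal operation on cyclobutenone and the ynol ether forms both bonds, closes ring A and installs the C2' hydroxyl, the C6' methoxy group and the complete chain with correct regiochemistry. The precursor is a methyl ynol ether whose propargylic carbon (future C1) carries a silyl ether and an eight-methylene tether ending in a benzyl-protected phenol; the C1 oxygen is later oxidised to the ketone.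

Key step: step 7

Remark: chain carbon C1 is stereogenic only in 9, 10 and 16–21 and becomes the ketone carbon in step 10, so these compounds are made and used as racemates; the target has no stereocentre.

Step 1
Reactants: 1 1-(benzyloxy)-4-bromobenzene; 2 9-bromononan-1-ol
Product: 5 9-[4-(benzyloxy)phenyl]nonan-1-ol, via [4-(benzyloxy)phenyl]magnesium bromide 3 (not isolated), via chloromagnesium 9-bromononan-1-olate 4 (not isolated)
Conditions: (a) 1, Mg, THF, 50 °C; (b) 2, i-PrMgCl (1.0 equiv), THF, −20 °C; (c) 3 (1.3 equiv) added to 4, Li2CuCl4 (3 mol%), THF, 0 °C → rt; dilute HCl work-up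
Reagents that add atoms: none
Why: Copper-catalysed Kochi cross-coupling of an aryl Grignard reagent with a primary alkyl bromide should join the two fragments, because prior conversion of the hydroxyl into its magnesium alkoxide by a sacrificial Grignard reagent prevents protonation of the aryl nucleophile and the benzyl ether is inert.

Step 2
Reactants: 5 9-[4-(benzyloxy)phenyl]nonan-1-ol
Product: 6 9-[4-(benzyloxy)phenyl]nonanal
Conditions: TEMPO (10 mol%), PhI(OAc)2 (1.1 equiv), CH2Cl2, rt
Reagents that add atoms: none
Why: TEMPO-catalysed oxoammonium oxidation with PhI(OAc)2 as terminal oxidant should stop at the aldehyde under anhydrous conditions and leaves the benzyl aryl ether untouched.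

Step 3
Reactants: 6 9-[4-(benzyloxy)phenyl]nonanal; 7 2-chloro-1,1-dimethoxyethane
Product: 9 rac-11-[4-(benzyloxy)phenyl]-1-methoxyundec-1-yn-3-ol, via lithium methoxyacetylide 8 (not isolated)
Conditions: 7 (1.5 equiv), LiNEt2 (4.4 equiv, from Et2NH and n-BuLi), THF, 0 °C; then 6, −78 → −20 °C; pH 7 phosphate buffer; Et3N-deactivated silica
Reagents that add atoms: none
Why: Threefold action of the amide base on the chloroacetal (loss of methanol, loss of HCl, deprotonation) should give the acetylide, which undergoes 1,2-addition to the aldehyde; the carbinol centre is formed without control (racemic), which is harmless because it is oxidised later, and the neutral work-up avoids Meyer–Schuster rearrangement.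

Step 4
Reactants: 9 rac-11-[4-(benzyloxy)phenyl]-1-methoxyundec-1-yn-3-ol
Product: 10 rac-1-(benzyloxy)-4-{9-[(tert-butyldimethylsilyl)oxy]-11-methoxyundec-10-yn-1-yl}benzene
Conditions: TBSCl (1.5 equiv), imidazole (3 equiv), DMF, 0 °C → rt; Et3N-deactivated silica
Reagents that add atoms: tert-butyldimethylsilyl chloride, CC(C)(C)[Si](C)(C)Cl
Why: Imidazole-promoted O-silylation of a secondary alcohol should proceed cleanly, the excess imidazole keeping the medium non-acidic so that the acid-sensitive ynol ether and propargylic C–O bond survive.

Step 5
Reactants: 11 3-oxocyclobutane-1-carboxylic acid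
Product: 13 3-bromocyclobutan-1-one, via 3-oxocyclobutane-1-carbonyl hypobromite 12 (not isolated)
Conditions: HgO (red), Br2, MgSO4, CH2Cl2, reflux
Reagents that add atoms: bromine, BrBr
Why: In this Cristol–Firth variant of the Hunsdiecker reaction the acyl hypobromite formed from the mercury carboxylate and bromine should decarboxylate by a radical chain to the secondary bromide, the ring ketone being inert.

Step 6
Reactants: 13 3-bromocyclobutan-1-one
Product: 14 cyclobut-2-en-1-one
Conditions: n-Bu3N (neat), rt, reduced pressure, product collected at −78 °C and diluted at once with cold toluene; used the same day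
Reagents that add atoms: none
Why: Amine-mediated beta-elimination (E1cB-type dehydrobromination) of the beta-bromo ketone should give the enone, and the non-volatile amine lets the volatile product be removed by vacuum transfer as it forms and kept as a cold dilute solution, which limits polymerisation.

Step 7
Reactants: 14 cyclobut-2-en-1-one; 10 rac-1-(benzyloxy)-4-{9-[(tert-butyldimethylsilyl)oxy]-11-methoxyundec-10-yn-1-yl}benzene
Product: 19 rac-2-{9-[4-(benzyloxy)phenyl]-1-[(tert-butyldimethylsilyl)oxy]nonyl}-3-methoxyphenol, via vinylketene 15 (not isolated), via 4-vinylcyclobutenone 16 (not isolated), via dienylketene 17 (not isolated), via cyclohexa-2,4-dienone 18 (not isolated)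
Conditions: 10 (1.0 equiv), toluene, 80 °C, argon; 14 (2.5 equiv, cold 0.5 M toluene solution) by syringe pump over 6 h; then 110 °C, 2 h
Reagents that add atoms: none
Why: Conrotatory four-electron electrocyclic opening of 14 (cleaving the bond that later returns as C2'–C3') should give vinylketene 15, which undergoes a regiospecific [2+2] cycloaddition with 10 in which the ketene carbonyl carbon bonds to the oxygen-remote alkyne carbon (C2'–C1') and the ketene alpha carbon to the methoxy-bearing carbon (C5'–C6'), giving 4-vinylcyclobutenone 16. Heating opens 16 by a second four-electron electrocyclic reaction to dienylketene 17, and ring A is closed by thermal disrotatory six-electron electrocyclisation between the ketene carbon C2' and the vinyl terminus C3' to give dienone 18, which tautomerises to phenol 19. The closest known reaction type is the Danheiser benzannulation of cyclobutenones with 1-alkoxyalkynes, which gives 2-substituted resorcinol monoethers. No stereocentre is created: the silyloxy carbon passes through unchanged as a racemate and the ring stereocentre of 16 is destroyed on opening. The step needs regioselectivity in the ketene–alkyne union, and this is secured by the polarisation of the ynol ether, whose methoxy group makes the remote carbon the nucleophile toward the ketene carbonyl; the propargylic silyl ether (in place of a ketone) keeps that carbon electron-rich, and a methyl ynol ether cannot lose an alkene by retro-ene fragmentation at these temperatures. Slow addition keeps 14 and 15 dilute so that capture by 10 can compete with their self-condensation, and since all atoms of 14 and 10 end up in 19 no co-product is formed.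

Step 8
Reactants: 19 rac-2-{9-[4-(benzyloxy)phenyl]-1-[(tert-butyldimethylsilyl)oxy]nonyl}-3-methoxyphenol
Product: 20 rac-tert-butyl({9-[4-(benzyloxy)phenyl]-1-(2,6-dimethoxyphenyl)nonyl}oxy)dimethylsilane
Conditions: MeI (3 equiv), K2CO3 (2 equiv), DMF, rt
Reagents that add atoms: iodomethane, CI
Why: Williamson O-methylation (SN2 of the phenoxide on iodomethane) should give the second aryl methyl ether, and the alkyl silyl ether and benzyl ether are stable to carbonate in an aprotic solvent.

Step 9
Reactants: 20 rac-tert-butyl({9-[4-(benzyloxy)phenyl]-1-(2,6-dimethoxyphenyl)nonyl}oxy)dimethylsilane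
Product: 21 rac-9-[4-(benzyloxy)phenyl]-1-(2,6-dimethoxyphenyl)nonan-1-ol
Conditions: TBAF (2 equiv), THF, rt → 50 °C
Reagents that add atoms: none
Why: Fluoride-induced cleavage of the Si–O bond should free the carbinol, and basic fluoride is chosen over acid because this electron-rich benzylic alcohol would ionise and dehydrate under acidic conditions.

Step 10
Reactants: 21 rac-9-[4-(benzyloxy)phenyl]-1-(2,6-dimethoxyphenyl)nonan-1-ol
Product: 22 9-[4-(benzyloxy)phenyl]-1-(2,6-dimethoxyphenyl)nonan-1-one
Conditions: Dess–Martin periodinane (1.5 equiv), NaHCO3, CH2Cl2, 0 °C → rt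
Reagents that add atoms: none
Why: Dess–Martin oxidation (ligand exchange at iodine, then removal of the carbinol hydrogen) should convert the hindered secondary benzylic alcohol into the ketone under bicarbonate buffering, which protects the acid-sensitive carbinol; the racemic centre disappears here.

Step 11
Reactants: 22 9-[4-(benzyloxy)phenyl]-1-(2,6-dimethoxyphenyl)nonan-1-one
Product: 23 1-(2,6-dimethoxyphenyl)-9-(4-hydroxyphenyl)nonan-1-one
Conditions: H2 (1 atm), 10% Pd/C, EtOAc, rt
Reagents that add atoms: none
Why: Catalytic hydrogenolysis of the benzyl aryl ether should release the phenol, while the doubly ortho-substituted aryl ketone, twisted out of conjugation, is not reduced under neutral conditions.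

Compound list
1 | 1-(benzyloxy)-4-bromobenzene | Brc1ccc(OCc2ccccc2)cc1 | starting material
2 | 9-bromononan-1-ol | OCCCCCCCCCBr | starting material
3 | [4-(benzyloxy)phenyl]magnesium bromide (formed in situ) | Br[Mg]c1ccc(OCc2ccccc2)cc1 | intermediate
4 | chloromagnesium 9-bromononan-1-olate (formed in situ) | Cl[Mg]OCCCCCCCCCBr | intermediate
5 | 9-[4-(benzyloxy)phenyl]nonan-1-ol | OCCCCCCCCCc1ccc(OCc2ccccc2)cc1 | intermediate
6 | 9-[4-(benzyloxy)phenyl]nonanal | O=CCCCCCCCCc1ccc(OCc2ccccc2)cc1 | intermediate
7 | 2-chloro-1,1-dimethoxyethane | COC(CCl)OC | starting material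
8 | lithium methoxyacetylide (formed in situ) | [Li]C#COC | intermediate
9 | rac-11-[4-(benzyloxy)phenyl]-1-methoxyundec-1-yn-3-ol | COC#CC(O)CCCCCCCCc1ccc(OCc2ccccc2)cc1 | intermediate
10 | rac-1-(benzyloxy)-4-{9-[(tert-butyldimethylsilyl)oxy]-11-methoxyundec-10-yn-1-yl}benzene | COC#CC(O[Si](C)(C)C(C)(C)C)CCCCCCCCc1ccc(OCc2ccccc2)cc1 | intermediate
11 | 3-oxocyclobutane-1-carboxylic acid | O=C1CC(C(=O)O)C1 | starting material
12 | 3-oxocyclobutane-1-carbonyl hypobromite (formed in situ) | O=C1CC(C(=O)OBr)C1 | intermediate
13 | 3-bromocyclobutan-1-one | O=C1CC(Br)C1 | intermediate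
14 | cyclobut-2-en-1-one | O=C1C=CC1 | intermediate
15 | vinylketene, buta-1,3-dien-1-one (formed in situ) | C=CC=C=O | intermediate
16 | 2-{9-[4-(benzyloxy)phenyl]-1-[(tert-butyldimethylsilyl)oxy]nonyl}-4-ethenyl-3-methoxycyclobut-2-en-1-one (formed in situ; mixture of racemic diastereomers) | O=C1C(C=C)C(OC)=C1C(O[Si](C)(C)C(C)(C)C)CCCCCCCCc2ccc(OCc3ccccc3)cc2 | intermediate
17 | rac-(3E)-2-{9-[4-(benzyloxy)phenyl]-1-[(tert-butyldimethylsilyl)oxy]nonyl}-3-methoxyhexa-1,3,5-trien-1-one (formed in situ; ketene-bearing carbon and vinyl group cis across the C3=C4 bond) | C=C\C=C(OC)/C(=C=O)C(O[Si](C)(C)C(C)(C)C)CCCCCCCCc1ccc(OCc2ccccc2)cc1 | intermediate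
18 | rac-2-{9-[4-(benzyloxy)phenyl]-1-[(tert-butyldimethylsilyl)oxy]nonyl}-3-methoxycyclohexa-2,4-dien-1-one (formed in situ) | O=C1CC=CC(OC)=C1C(O[Si](C)(C)C(C)(C)C)CCCCCCCCc2ccc(OCc3ccccc3)cc2 | intermediate
19 | rac-2-{9-[4-(benzyloxy)phenyl]-1-[(tert-butyldimethylsilyl)oxy]nonyl}-3-methoxyphenol | COc1cccc(O)c1C(O[Si](C)(C)C(C)(C)C)CCCCCCCCc1ccc(OCc2ccccc2)cc1 | intermediate
20 | rac-tert-butyl({9-[4-(benzyloxy)phenyl]-1-(2,6-dimethoxyphenyl)nonyl}oxy)dimethylsilane | COc1cccc(OC)c1C(O[Si](C)(C)C(C)(C)C)CCCCCCCCc1ccc(OCc2ccccc2)cc1 | intermediate
21 | rac-9-[4-(benzyloxy)phenyl]-1-(2,6-dimethoxyphenyl)nonan-1-ol | COc1cccc(OC)c1C(O)CCCCCCCCc1ccc(OCc2ccccc2)cc1 | intermediate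
22 | 9-[4-(benzyloxy)phenyl]-1-(2,6-dimethoxyphenyl)nonan-1-one | COc1cccc(OC)c1C(=O)CCCCCCCCc1ccc(OCc2ccccc2)cc1 | intermediate
23 | 1-(2,6-dimethoxyphenyl)-9-(4-hydroxyphenyl)nonan-1-one | COc1cccc(OC)c1C(=O)CCCCCCCCc1ccc(O)cc1 | target

Total step count: 11. Longest linear sequence: 9 steps (steps 1, 2, 3, 4, 7, 8, 9, 10, 11); steps 5 and 6 are a two-step side branch.

Steps most likely to fail

1. Step 7. Self-condensation or polymerisation of cyclobutenone and of the vinylketene may outrun capture by an alkyne whose reacting carbon is shielded by the neighbouring silyloxy-bearing carbon and slightly deactivated by its oxygen. The ynol ether may also add directly across the strained enone double bond, and the product phenol may be acylated by excess vinylketene. Fallback: ring A is taken intact from an arene and not built. The fallback sets out from aldehyde 6. 1,3-Dimethoxybenzene is lithiated between its two methoxy groups (n-BuLi, THF, 0 °C → rt, directed ortho-metalation) to give (2,6-dimethoxyphenyl)lithium F1, which is added to 6 at −78 °C. Aqueous work-up should give the benzylic alcohol directly, so the route is rejoined at 21 and finished by steps 10 and 11.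

2. Step 3. The methoxyethynyl carbinol may be lost by acid-triggered Meyer–Schuster rearrangement to the unsaturated methyl ester during work-up or chromatography, and residual amide base may enolise the aldehyde. Fallback: the acetylene is prepared separately and the free carbinol is never isolated. The fallback sets out from chloroacetal 7, which with NaNH2 in liquid NH3 gives sodium methoxyacetylide F2; hydrolysis with cold brine and distillation give methoxyacetylene F3. Deprotonation with n-BuLi (THF, −78 °C) gives amine-free lithium methoxyacetylide 8, which is added to aldehyde 6. The resulting lithium rac-11-[4-(benzyloxy)phenyl]-1-methoxyundec-1-yn-3-olate F4 is silylated in the same flask (TBSCl, DMPU, −78 → 0 °C), and the route is rejoined at 10.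

3. Step 1. Copper-catalysed coupling of the aryl nucleophile may be slow, allowing biaryl homocoupling and reduction or elimination of the bromide, and incompletely deprotonated hydroxyl may protonate the Grignard reagent. Fallback: the aryl–chain bond is made by palladium catalysis at an alkyne. The fallback sets out from aryl bromide 1, which undergoes Sonogashira coupling with non-8-yn-1-ol (Pd(PPh3)2Cl2, CuI, Et3N, 70 °C) to give 9-[4-(benzyloxy)phenyl]non-8-yn-1-ol F5. Hydrogenation of the triple bond over PtO2 (H2, 1 atm, EtOAc, rt), a catalyst that does not readily cleave benzyl aryl ethers, should give the saturated alcohol, and the route is rejoined at 5.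

Further compounds
F1 | step 7 | (2,6-dimethoxyphenyl)lithium | COc1cccc(OC)c1[Li]
F2 | step 3 | sodium methoxyacetylide | [Na]C#COC
F3 | step 3 | methoxyacetylene | C#COC
F4 | step 3 | lithium rac-11-[4-(benzyloxy)phenyl]-1-methoxyundec-1-yn-3-olate | COC#CC(O[Li])CCCCCCCCc1ccc(OCc2ccccc2)cc1
F5 | step 1 | 9-[4-(benzyloxy)phenyl]non-8-yn-1-ol | OCCCCCCCC#Cc1ccc(OCc2ccccc2)cc1
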